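**Retrosynthetic overview**

- The target is ring B (2,4-dihydroxy-3-methylbenzoic acid) whose C6 CH2–O carries the 2,4-dihydroxy-3,6-dimethylbenzoyl group (ring A). The last disconnections are protecting groups only: the aryl silyl ether at ring A C4, then the PMB ester and two MOM ethers on ring B.
- Key disconnection: ring A is opened at C1–C2, C2–C3 and C4–C5 (C5–C6 traces to a Wolff shift), back to an α-diazo enone already esterified to ring B plus 1-(triisopropylsiloxy)propyne. The feature used is the row C2(OH)–C3(CH3)–C4(O) of ring A, which is the ketene carbonyl plus the two alkyne carbons; C5(H), C6(CH3) and the ester-bearing C1 are the diazo carbon and the β-methyl enoate.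
- The diazo enone comes from the methyl ketone by trifluoroacetylation and diazo transfer; the methyl ketone comes from Steglich esterification of the ring B benzylic alcohol with (E)-3-methyl-4-oxopent-2-enoic acid (Wittig reaction on butane-2,3-dione).
- The ring B alcohol comes from a phthalide (hydroxide opening, PMB alkylation), itself made by ortho-lithiation and carboxylation of the MOM-protected benzyl alcohol from 3,5-dihydroxy-4-methylbenzoic acid; the siloxyalkyne comes from ethyl acetate by ynolate homologation.
- Ring order: ring B is bought as an arene; its lactone ring is closed (step 3) and reopened (step 4) only to install the C1 carboxyl; ring A is formed last, in step 10.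

Key step: step 10

Remark: the target has no stereocentre; the only stereochemical element in the route is the E geometry of the enoate alkene, set in step 5 and consumed in step 10.

**Route**

Step 1
Reactants: 1 3,5-dihydroxy-4-methylbenzoic acid
Product: 2 methoxymethyl 3,5-bis(methoxymethoxy)-4-methylbenzoate
Conditions: MOMCl (4 equiv), i-Pr2NEt, CH2Cl2, 0 °C to rt
Reagents that add atoms: chloromethyl methyl ether, COCCl
Why: O-alkylation (Williamson type) of both phenols and the carboxylate by the reactive α-chloro ether under amine base should give the tris-MOM compound in one operation.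

Step 2
Reactants: 2 methoxymethyl 3,5-bis(methoxymethoxy)-4-methylbenzoate
Product: 3 [3,5-bis(methoxymethoxy)-4-methylphenyl]methanol
Conditions: LiAlH4, THF, 0 °C
Reagents that add atoms: none
Why: Hydride reduction of the ester to the primary benzylic alcohol should proceed cleanly, since aryl MOM ethers are inert to LiAlH4.

Step 3
Reactants: 3 [3,5-bis(methoxymethoxy)-4-methylphenyl]methanol
Product: 6 5,7-bis(methoxymethoxy)-6-methyl-2-benzofuran-1(3H)-one, via dilithiated benzyl alkoxide 4 (not isolated), via hydroxy acid 5 (not isolated)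
Conditions: n-BuLi (2.5 equiv), TMEDA, THF, −20 to 0 °C; CO2, −78 °C to rt; 1 M HCl (pH 2), 0 °C to rt
Reagents that add atoms: carbon dioxide, O=C=O; n-butyllithium, [Li]CCCC (lithium held in 4 only)
Why: Directed ortho-metalation, in which the lithium alkoxide and the neighbouring MOM ether jointly direct ring lithiation to C2 (C4 is blocked by methyl), followed by carboxylation and acid-promoted lactonisation of the hydroxy acid, should give the phthalide.

Step 4
Reactants: 6 5,7-bis(methoxymethoxy)-6-methyl-2-benzofuran-1(3H)-one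
Product: 8 4-methoxybenzyl 6-(hydroxymethyl)-2,4-bis(methoxymethoxy)-3-methylbenzoate, via sodium carboxylate 7 (not isolated)
Conditions: NaOH (1.0 equiv), THF/H2O, 60 °C; evaporate, toluene azeotrope; PMBCl, Bu4NI (cat.), DMF, rt
Reagents that add atoms: sodium hydroxide, [Na+].[OH-]; 4-methoxybenzyl chloride, COc1ccc(CCl)cc1
Why: Lactone saponification followed by SN2 O-alkylation of the carboxylate should give the hydroxy ester, because with exactly one equivalent of hydroxide no alkoxide remains to etherify or relactonise and the doubly ortho-substituted ester is slow to cyclise; the product is used promptly.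

Step 5
Reactants: 9 butane-2,3-dione; 10 tert-butyl (triphenylphosphoranylidene)acetate
Product: 11 tert-butyl (2E)-3-methyl-4-oxopent-2-enoate
Conditions: 9 (3 equiv), CH2Cl2, rt
Reagents that add atoms: none
Why: Wittig olefination of one carbonyl of the activated 1,2-diketone by a stabilised ylide (excess diketone suppresses double olefination) should give mainly the thermodynamically preferred E alkene, with the acetyl group trans to the ester.

Step 6
Reactants: 11 tert-butyl (2E)-3-methyl-4-oxopent-2-enoate
Product: 12 (2E)-3-methyl-4-oxopent-2-enoic acid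
Conditions: CF3CO2H, CH2Cl2, rt
Reagents that add atoms: none
Why: Acidolysis of the tert-butyl ester with loss of 2-methylpropene should free the acid without touching the enone or its geometry.

Step 7
Reactants: 8 4-methoxybenzyl 6-(hydroxymethyl)-2,4-bis(methoxymethoxy)-3-methylbenzoate; 12 (2E)-3-methyl-4-oxopent-2-enoic acid
Product: 13 4-methoxybenzyl 2,4-bis(methoxymethoxy)-3-methyl-6-({[(2E)-3-methyl-4-oxopent-2-enoyl]oxy}methyl)benzoate
Conditions: DCC, DMAP (cat.), CH2Cl2, 0 °C to rt
Reagents that add atoms: none
Why: Steglich esterification should acylate the primary benzylic alcohol through the DMAP-activated acyl donor much faster than the neutral alcohol can attack its own hindered PMB ester.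

Step 8
Reactants: 13 4-methoxybenzyl 2,4-bis(methoxymethoxy)-3-methyl-6-({[(2E)-3-methyl-4-oxopent-2-enoyl]oxy}methyl)benzoate
Product: 15 4-methoxybenzyl 6-({[(2E)-5-diazo-3-methyl-4-oxopent-2-enoyl]oxy}methyl)-2,4-bis(methoxymethoxy)-3-methylbenzoate, via trifluoroacetyl diketone 14 (not isolated)
Conditions: LiN(SiMe3)2, THF, −78 °C (13 added to the base); CF3CO2CH2CF3, −78 °C; cold 0.5 M HCl wash; then 4-acetamidobenzenesulfonyl azide, Et3N, H2O, MeCN, rt
Reagents that add atoms: 4-acetamidobenzenesulfonyl azide, CC(=O)Nc1ccc(cc1)S(=O)(=O)N=[N+]=[N-]; 2,2,2-trifluoroethyl trifluoroacetate, O=C(OCC(F)(F)F)C(F)(F)F (atoms held in 14 only)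
Why: Detrifluoroacetylative diazo transfer should work because kinetic enolisation occurs at the acetyl methyl (the three esters have no α-hydrogen), Claisen trifluoroacetylation activates that carbon for Regitz diazo transfer, and the trifluoroacetyl group then leaves on the sulfonamide nitrogen.

Step 9
Reactants: 16 ethyl acetate
Product: 19 1-(triisopropylsiloxy)propyne, via dibromo enolate 17 (not isolated), via lithium propynolate 18 (not isolated)
Conditions: CH2Br2, lithium 2,2,6,6-tetramethylpiperidide, THF, −78 °C; LiN(SiMe3)2; s-BuLi, −78 °C to rt; i-Pr3SiCl, −78 to 0 °C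
Reagents that add atoms: dibromomethane, BrCBr; chlorotriisopropylsilane, CC(C)[Si](Cl)(C(C)C)C(C)C
Why: Kowalski ester homologation, in which LiCHBr2 adds to the ester, the dibromo ketone enolate undergoes bromine–lithium exchange and a 1,2-methyl shift to the ynolate, and the bulky chlorosilane traps the ynolate on oxygen, should give the siloxyalkyne.

Step 10
Reactants: 15 4-methoxybenzyl 6-({[(2E)-5-diazo-3-methyl-4-oxopent-2-enoyl]oxy}methyl)-2,4-bis(methoxymethoxy)-3-methylbenzoate; 19 1-(triisopropylsiloxy)propyne
Product: 24 4-methoxybenzyl 6-[({2-hydroxy-3,6-dimethyl-4-[(triisopropylsilyl)oxy]benzoyl}oxy)methyl]-2,4-bis(methoxymethoxy)-3-methylbenzoate, via vinylketene 20 (not isolated), via cyclobutenone 21 (not isolated), via dienylketene 22 (not isolated), via cyclohexadienone 23 (not isolated)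
Conditions: 19 (2 equiv), hν (medium-pressure Hg lamp, Pyrex filter), degassed ClCH2CH2Cl, rt; then 80 °C
Reagents that add atoms: none
Why: Light expels N2 from 15 and the alkenyl group shifts to the former diazo carbon (photochemical Wolff rearrangement, which makes C5–C6), giving the E-vinylketene 20. Its electrophilic carbonyl carbon is attacked by the nucleophilic, methyl-bearing carbon of 19, and the (2+2) cycloaddition forms C2–C3 and C4–C5 in the 4-alkenylcyclobutenone 21. Thermal conrotatory 4π opening of 21 gives dienylketene 22, and thermal disrotatory 6π electrocyclisation bonds the ketene carbon to the ester-bearing alkene terminus (C1–C2), so that ring A closes as the six-membered cyclohexadienone 23, which enolises to phenol 24. The closest known reaction type is the second-generation Danheiser benzannulation of α-diazo enones with siloxyalkynes, which gives resorcinol monosilyl ethers. No stereocentre is formed, because the sp3 carbons of 21 and 23 are lost on ring opening and aromatisation. Two selectivities are needed: the (2+2) regiochemistry, secured by the oxygen polarisation of the siloxyalkyne, and closure through carbon and not through the ester oxygen, secured by the E alkene, which holds the ester on the outer side of the triene terminus; the Pyrex filter keeps the light off the benzoate chromophores and the excess of 19 keeps the ketene from acylating the product phenol.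

Step 11
Reactants: 24 4-methoxybenzyl 6-[({2-hydroxy-3,6-dimethyl-4-[(triisopropylsilyl)oxy]benzoyl}oxy)methyl]-2,4-bis(methoxymethoxy)-3-methylbenzoate
Product: 25 4-methoxybenzyl 6-{[(2,4-dihydroxy-3,6-dimethylbenzoyl)oxy]methyl}-2,4-bis(methoxymethoxy)-3-methylbenzoate
Conditions: Bu4NF, AcOH, THF, 0 °C
Reagents that add atoms: none
Why: Fluoride-induced desilylation of the aryl silyl ether is fast at 0 °C, and the acetic acid buffer should keep the three ester groups intact.

Step 12
Reactants: 25 4-methoxybenzyl 6-{[(2,4-dihydroxy-3,6-dimethylbenzoyl)oxy]methyl}-2,4-bis(methoxymethoxy)-3-methylbenzoate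
Product: 26 6-{[(2,4-dihydroxy-3,6-dimethylbenzoyl)oxy]methyl}-2,4-dihydroxy-3-methylbenzoic acid
Conditions: CF3CO2H, CH2Cl2, H2O (5 equiv), anisole (10 equiv), 0 °C to rt
Reagents that add atoms: none
Why: Acidolysis should cleave the PMB ester by ionisation to the 4-methoxybenzyl cation (trapped by anisole in a Friedel–Crafts alkylation) and hydrolyse both MOM acetals, while the central benzylic ester survives because its benzylic carbon is meta to both ring B oxygens and ortho to the carboxyl and so cannot ionise.

**Compound list**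

1 | 3,5-dihydroxy-4-methylbenzoic acid | Cc1c(O)cc(C(=O)O)cc1O | starting material
2 | methoxymethyl 3,5-bis(methoxymethoxy)-4-methylbenzoate | COCOC(=O)c1cc(OCOC)c(C)c(OCOC)c1 | intermediate
3 | [3,5-bis(methoxymethoxy)-4-methylphenyl]methanol | OCc1cc(OCOC)c(C)c(OCOC)c1 | intermediate
4 | lithium [2-lithio-3,5-bis(methoxymethoxy)-4-methylphenyl]methanolate (dilithiated benzyl alkoxide) | [Li]OCc1cc(OCOC)c(C)c(OCOC)c1[Li] | intermediate
5 | 6-(hydroxymethyl)-2,4-bis(methoxymethoxy)-3-methylbenzoic acid (hydroxy acid) | OCc1cc(OCOC)c(C)c(OCOC)c1C(=O)O | intermediate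
6 | 5,7-bis(methoxymethoxy)-6-methyl-2-benzofuran-1(3H)-one | O=C1OCc2cc(OCOC)c(C)c(OCOC)c12 | intermediate
7 | sodium 6-(hydroxymethyl)-2,4-bis(methoxymethoxy)-3-methylbenzoate (sodium carboxylate) | OCc1cc(OCOC)c(C)c(OCOC)c1C(=O)[O-].[Na+] | intermediate
8 | 4-methoxybenzyl 6-(hydroxymethyl)-2,4-bis(methoxymethoxy)-3-methylbenzoate | OCc1cc(OCOC)c(C)c(OCOC)c1C(=O)OCc1ccc(OC)cc1 | intermediate
9 | butane-2,3-dione | CC(=O)C(C)=O | starting material
10 | tert-butyl (triphenylphosphoranylidene)acetate | CC(C)(C)OC(=O)C=P(c1ccccc1)(c1ccccc1)c1ccccc1 | starting material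
11 | tert-butyl (2E)-3-methyl-4-oxopent-2-enoate | CC(=O)/C(C)=C/C(=O)OC(C)(C)C | intermediate
12 | (2E)-3-methyl-4-oxopent-2-enoic acid | CC(=O)/C(C)=C/C(=O)O | intermediate
13 | 4-methoxybenzyl 2,4-bis(methoxymethoxy)-3-methyl-6-({[(2E)-3-methyl-4-oxopent-2-enoyl]oxy}methyl)benzoate | CC(=O)/C(C)=C/C(=O)OCc1cc(OCOC)c(C)c(OCOC)c1C(=O)OCc1ccc(OC)cc1 | intermediate
14 | 4-methoxybenzyl 2,4-bis(methoxymethoxy)-3-methyl-6-({[(2E)-7,7,7-trifluoro-3-methyl-4,6-dioxohept-2-enoyl]oxy}methyl)benzoate (trifluoroacetyl diketone) | O=C(CC(=O)/C(C)=C/C(=O)OCc1cc(OCOC)c(C)c(OCOC)c1C(=O)OCc1ccc(OC)cc1)C(F)(F)F | intermediate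
15 | 4-methoxybenzyl 6-({[(2E)-5-diazo-3-methyl-4-oxopent-2-enoyl]oxy}methyl)-2,4-bis(methoxymethoxy)-3-methylbenzoate | [N-]=[N+]=CC(=O)/C(C)=C/C(=O)OCc1cc(OCOC)c(C)c(OCOC)c1C(=O)OCc1ccc(OC)cc1 | intermediate
16 | ethyl acetate | CCOC(C)=O | starting material
17 | lithium 1,1-dibromoprop-1-en-2-olate (dibromo enolate) | [Li+].[O-]C(C)=C(Br)Br | intermediate
18 | lithium prop-1-yn-1-olate (lithium propynolate) | [Li+].[O-]C#CC | intermediate
19 | 1-(triisopropylsiloxy)propyne | CC#CO[Si](C(C)C)(C(C)C)C(C)C | intermediate
20 | 4-methoxybenzyl 2,4-bis(methoxymethoxy)-3-methyl-6-({[(2E)-3-methyl-5-oxopenta-2,4-dienoyl]oxy}methyl)benzoate (vinylketene) | O=C=C/C(C)=C/C(=O)OCc1cc(OCOC)c(C)c(OCOC)c1C(=O)OCc1ccc(OC)cc1 | intermediate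
21 | 4-methoxybenzyl 2,4-bis(methoxymethoxy)-3-methyl-6-{[((2E)-3-{3-methyl-4-oxo-2-[(triisopropylsilyl)oxy]cyclobut-2-en-1-yl}but-2-enoyl)oxy]methyl}benzoate (cyclobutenone, racemic at the ring CH) | O=C1C(C)=C(O[Si](C(C)C)(C(C)C)C(C)C)C1/C(C)=C/C(=O)OCc1cc(OCOC)c(C)c(OCOC)c1C(=O)OCc1ccc(OC)cc1 | intermediate
22 | 4-methoxybenzyl 6-[({(2E,4E)-3,6-dimethyl-7-oxo-5-[(triisopropylsilyl)oxy]hepta-2,4,6-trienoyl}oxy)methyl]-2,4-bis(methoxymethoxy)-3-methylbenzoate (dienylketene, C3 and C6 of the chain cis across C4=C5) | O=C=C(C)/C(O[Si](C(C)C)(C(C)C)C(C)C)=C\C(C)=C\C(=O)OCc1cc(OCOC)c(C)c(OCOC)c1C(=O)OCc1ccc(OC)cc1 | intermediate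
23 | 4-methoxybenzyl 6-{[({3,6-dimethyl-2-oxo-4-[(triisopropylsilyl)oxy]cyclohexa-3,5-dien-1-yl}carbonyl)oxy]methyl}-2,4-bis(methoxymethoxy)-3-methylbenzoate (cyclohexadienone, racemic at C1 of the dienone) | O=C1C(C)=C(O[Si](C(C)C)(C(C)C)C(C)C)C=C(C)C1C(=O)OCc1cc(OCOC)c(C)c(OCOC)c1C(=O)OCc1ccc(OC)cc1 | intermediate
24 | 4-methoxybenzyl 6-[({2-hydroxy-3,6-dimethyl-4-[(triisopropylsilyl)oxy]benzoyl}oxy)methyl]-2,4-bis(methoxymethoxy)-3-methylbenzoate | Cc1cc(O[Si](C(C)C)(C(C)C)C(C)C)c(C)c(O)c1C(=O)OCc1cc(OCOC)c(C)c(OCOC)c1C(=O)OCc1ccc(OC)cc1 | intermediate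
25 | 4-methoxybenzyl 6-{[(2,4-dihydroxy-3,6-dimethylbenzoyl)oxy]methyl}-2,4-bis(methoxymethoxy)-3-methylbenzoate | Cc1cc(O)c(C)c(O)c1C(=O)OCc1cc(OCOC)c(C)c(OCOC)c1C(=O)OCc1ccc(OC)cc1 | intermediate
26 | 6-{[(2,4-dihydroxy-3,6-dimethylbenzoyl)oxy]methyl}-2,4-dihydroxy-3-methylbenzoic acid | Cc1cc(O)c(C)c(O)c1C(=O)OCc1cc(O)c(C)c(O)c1C(=O)O | target

**Summary**

Total step count: 12. Longest linear sequence: 9 steps (steps 1, 2, 3, 4, 7, 8, 10, 11, 12).

**Steps most likely to fail**

Step 10. What may go wrong: E-to-Z photoisomerisation of the enoate before or after loss of N2, after which the Z-vinylketene can close through the ester oxygen instead of through carbon; dipolar cycloaddition of the diazo group to the electron-poor alkene of a second molecule; acylation of the product phenol by the ketene. Fallback: the benzannulation is given up and the central ester is made from a preformed ring A acid. Commercial methyl 2,4-dihydroxy-3,6-dimethylbenzoate is saponified (KOH, H2O/DMSO, then cold acidification with HCl) to 2,4-dihydroxy-3,6-dimethylbenzoic acid F1. Alcohol 8 is then esterified with it under Mitsunobu conditions (PPh3, diisopropyl azodicarboxylate, THF, 0 °C), where the carboxylic acid, far more acidic than the phenols, is the nucleophile that displaces the activated benzylic oxygen. This sets out from 8 and comes back to the route at 25.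

Step 8. What may go wrong: deprotonation at the C3 methyl (extended dienolate) in competition with the acetyl methyl, and conjugate addition of the enolate to 13 that has not yet been enolised. Fallback without a strong base, setting out from 13: soft enolisation (t-BuMe2SiOTf, Et3N, CH2Cl2, −78 to 0 °C) should give the 2-siloxydiene 4-methoxybenzyl 6-[({(2E)-4-[(tert-butyldimethylsilyl)oxy]-3-methylpenta-2,4-dienoyl}oxy)methyl]-2,4-bis(methoxymethoxy)-3-methylbenzoate F2. NBS (THF, 0 °C) should convert it into the bromomethyl ketone 4-methoxybenzyl 6-({[(2E)-5-bromo-3-methyl-4-oxopent-2-enoyl]oxy}methyl)-2,4-bis(methoxymethoxy)-3-methylbenzoate F3. N,N'-Ditosylhydrazine and DBU (THF, 0 °C) should then give the diazo ketone by N-alkylation and two sulfinate eliminations, which comes back to the route at 15.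

Step 3. What may go wrong: lateral metalation of the C4 methyl between the two MOM ethers in competition with ring metalation, and loss of the MOM ether ortho to the new carboxyl during the acid lactonisation. Fallback, setting out from 3: electrophilic bromination (NBS, MeCN, 0 °C) at the ring position ortho and para to the two MOM ethers should give [2-bromo-3,5-bis(methoxymethoxy)-4-methylphenyl]methanol F4. Palladium-catalysed carbonylative lactonisation (Pd(OAc)2, 1,1'-bis(diphenylphosphino)ferrocene, CO (1 atm), Et3N, DMF, 90 °C) should then close the lactone under non-acidic conditions, which comes back to the route at 6.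

**Further compounds**

F1 | step 10 | 2,4-dihydroxy-3,6-dimethylbenzoic acid | Cc1cc(O)c(C)c(O)c1C(=O)O
F2 | step 8 | 4-methoxybenzyl 6-[({(2E)-4-[(tert-butyldimethylsilyl)oxy]-3-methylpenta-2,4-dienoyl}oxy)methyl]-2,4-bis(methoxymethoxy)-3-methylbenzoate | C=C(O[Si](C)(C)C(C)(C)C)/C(C)=C/C(=O)OCc1cc(OCOC)c(C)c(OCOC)c1C(=O)OCc1ccc(OC)cc1
F3 | step 8 | 4-methoxybenzyl 6-({[(2E)-5-bromo-3-methyl-4-oxopent-2-enoyl]oxy}methyl)-2,4-bis(methoxymethoxy)-3-methylbenzoate | BrCC(=O)/C(C)=C/C(=O)OCc1cc(OCOC)c(C)c(OCOC)c1C(=O)OCc1ccc(OC)cc1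
F4 | step 3 | [2-bromo-3,5-bis(methoxymethoxy)-4-methylphenyl]methanol | OCc1cc(OCOC)c(C)c(OCOC)c1Br
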